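**The ceiling.** 50.0% of the E is what you should expect to react in this flask. Call this the G ceiling, the charged G as a fraction of the charged E.

E 0.50 M (in portions, 3); G 0.500 equiv; time 80 min; the portions of E follow each other after 5.0 min, the first at the start

    E + G → L + X (k1 = 5.6 L mol⁻¹ min⁻¹)
    L → Z (k2 = 0.15 min⁻¹)

- the reaction counts as stopped when no species that holds the E changes by six tenths of a point or more over the second half of the time
- run time (flask): 80 min

- why nothing more happens at 80 min, or that something still does (G has run out first / all of E has reacted / it is still moving)
- conversion of E at 80 min
- amount of Z at 80 min, in percent of the E charged

**Main step.** Take the first step by itself. Each event removes one E and one G, so the gap between their fractions stays put. Freeze that gap. Once the last portion is in, E stands 50.0% of the charge above G. So when G reaches zero, conversion equals the ceiling, and G is the limiting reagent. With E frozen at that remainder, G halves every 0.495 min, which is far shorter than the 80 min run.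

**Second step.** Now add L going to Z. This step takes no G and returns no E, so the conversion does not move. It changes what the converted E is. Its half-life is 4.62 min, longer than the first step's. From the last portion to the end, you have 15.1 of these half-lives. They leave 0.00275% of the L standing at that portion. So I put Z at the ceiling too.

**The portions.** The first two portions together hold 66.7% of the E, more than the ceiling. So the E charged before the last portion goes in at 10.0 min is already enough to take up the G charge. I expect the dosing to shift the timing, not the ceiling.

**The forecast.** It says G has run out first, with conversion 50% (49.8% to 50%) and Z 50% (49.7% to 50%). It has G “essentially used up shortly after the last portion goes in”.

**The result.** The simulated flask gives this for its end: G has run out first, with 0% of the G charge left at 80.0 min. In this flask conversion is 50.0% and Z is 50.0%, so conversion sits at the ceiling. The running short of G is the main reason: with that shortage taken away, conversion goes from 50.0% to 100%. A neighbour flask, the same recipe with 0.120 equiv of G, has a ceiling of 12.0%, and that flask converts 12.0%.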